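The target is diosmetin bearing a 4-hydroxybenzyl group at C8 of ring A, and everything rests on cutting the CH2–C1'' bond. The key step exploits the position of the C8 methylene ortho to the C7 hydroxyl: O7–C7–C8–CH2 is a latent o-quinone methide. In one operation the C8 dimethylaminomethyl derivative of diosmetin loses dimethylamine and an arylboronic acid, bound at O7, hands its ipso carbon to the exocyclic methylene, which rearomatises ring A and completes the carbon skeleton. The precursor is the C8 Mannich base of diosmetin with all three phenols free. The aryl donor is 4-(benzyloxy)phenylboronic acid, whose benzyl group is removed by a final hydrogenolysis.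

Key step: step 2

Remark on stereochemistry: the target SMILES contains no stereocentre, no stereogenic double bond and no hindered axis, so the compound is achiral and no step has to set or preserve configuration.

Remark on the aryl donor: the phenol of the boronic acid is carried as a benzyl ether because free p-hydroxyarylboronic acids protodeboronate thermally in hot dipolar aprotic solvents and their phenol can add to a quinone methide through oxygen or its ortho carbons. The C–C disconnection is the same.

Step 1
Reactants: 1 diosmetin; 2 dimethylmethyleneiminium iodide
Product: 3 8-[(dimethylamino)methyl]-5,7-dihydroxy-2-(3-hydroxy-4-methoxyphenyl)-4H-chromen-4-one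
Conditions: 2 (1.0 equiv, in portions), NaHCO3 (1.2 equiv), DMF, 0 °C → rt; pour into H2O (pH 7–8), filter
Reagents that add atoms: none
Why: Mannich aminomethylation with a preformed iminium salt is an electrophilic substitution that goes to the phloroglucinol-type ring A and not to the less activated ring B, and in 5,7-dihydroxyflavones, whose 5-OH is locked in a hydrogen bond to C4=O, it is known to take C8 ortho to the acidic 7-OH, while one exact equivalent of a weighable, formaldehyde-free reagent at low temperature should hold back a second attack at C6 and methylene-bridged dimers.

Step 2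
Reactants: 3 8-[(dimethylamino)methyl]diosmetin; 4 4-(benzyloxy)phenylboronic acid
Product: 7 8-[4-(benzyloxy)benzyl]-5,7-dihydroxy-2-(3-hydroxy-4-methoxyphenyl)-4H-chromen-4-one, via C7/C8 o-quinone methide 5 (not isolated), via O7 dihydrogen borate of the product 6 (not isolated)
Conditions: 4 (3 equiv), DMF, 120 °C, Ar stream; 3 in DMF added slowly by syringe pump; then aq. NH4Cl
Reagents that add atoms: none
Why: On heating, 3 reacts through its zwitterion (O7 phenolate, C8–CH2–NHMe2+) and expels dimethylamine in a 1,4-elimination, a mode of o-quinone methide generation established for 8-(dimethylaminomethyl)-7-hydroxychromones; the argon stream carries the volatile amine off, and since C8 has only one ortho hydroxyl (its other neighbour C8a bears the ring oxygen O1) only 5 can form. The Lewis-acidic boron of 4 binds O7 of 5, and the tetracoordinate boronate so formed shifts its aryl group from boron to the exocyclic CH2 through a six-membered transition state (O7, C7, C8, CH2, C1'', B), which makes the CH2–C1'' bond, restores aromatic ring A and leaves borate 6, hydrolysed to 7 on work-up. The closest known reaction type is the metal-free 1,4-addition of aryl- and alkenylboron reagents to o-quinone methides generated in situ from o-hydroxybenzylamines (phenolic Mannich and Petasis bases) or o-hydroxybenzyl alcohols, in which electron-rich aryl groups such as 4-alkoxyphenyl migrate best. No ring is closed and no stereocentre is formed. The step needs site selectivity in the aryl donor (bond at the carbon that bore boron): the intramolecular ipso delivery secures it, and the O-benzyl group removes the phenol that could add through oxygen or its ortho carbons and leaves head-room in temperature because the donor does not protodeboronate readily. It also needs chemoselectivity against capture of 5 by the nucleophilic C6 of a second flavone or by the free 5-, 7- and 3'-hydroxyls: slow addition of 3 to a threefold excess of 4 keeps 5 dilute, and O-adducts revert to 5 at this temperature whereas the aryl transfer is irreversible.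

Step 3
Reactants: 7 8-[4-(benzyloxy)benzyl]diosmetin
Product: 8 5,7-dihydroxy-2-(3-hydroxy-4-methoxyphenyl)-8-(4-hydroxybenzyl)-4H-chromen-4-one (target)
Conditions: H2 (1 atm), 10% Pd/C, THF–MeOH (1:1), rt
Reagents that add atoms: none
Why: Catalytic hydrogenolysis of an aryl benzyl ether is routine on polyhydroxyflavones, and at 1 atm and room temperature the benzylic C–O bond should be cleaved well before the conjugated C2–C3 double bond, the C4 carbonyl, the methyl ether or the diarylmethane CH2 (which has no C–heteroatom bond to cleave) are touched.

Compound list
1 | diosmetin, 5,7-dihydroxy-2-(3-hydroxy-4-methoxyphenyl)-4H-chromen-4-one | COc1ccc(-c2cc(=O)c3c(O)cc(O)cc3o2)cc1O | starting material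
2 | dimethylmethyleneiminium iodide | C=[N+](C)C.[I-] | starting material
3 | 8-[(dimethylamino)methyl]-5,7-dihydroxy-2-(3-hydroxy-4-methoxyphenyl)-4H-chromen-4-one | COc1ccc(-c2cc(=O)c3c(O)cc(O)c(CN(C)C)c3o2)cc1O | intermediate
4 | 4-(benzyloxy)phenylboronic acid | OB(O)c1ccc(OCc2ccccc2)cc1 | starting material
5 | 5-hydroxy-2-(3-hydroxy-4-methoxyphenyl)-8-methylidene-4H-chromene-4,7(8H)-dione (C7/C8 o-quinone methide, not isolated) | COc1ccc(C2=CC(=O)C3=C(O2)C(=C)C(=O)C=C3O)cc1O | intermediate
6 | 8-[4-(benzyloxy)benzyl]-5-hydroxy-2-(3-hydroxy-4-methoxyphenyl)-4-oxo-4H-chromen-7-yl dihydrogen borate (not isolated) | COc1ccc(-c2cc(=O)c3c(O)cc(OB(O)O)c(Cc4ccc(OCc5ccccc5)cc4)c3o2)cc1O | intermediate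
7 | 8-[4-(benzyloxy)benzyl]-5,7-dihydroxy-2-(3-hydroxy-4-methoxyphenyl)-4H-chromen-4-one | COc1ccc(-c2cc(=O)c3c(O)cc(O)c(Cc4ccc(OCc5ccccc5)cc4)c3o2)cc1O | intermediate
8 | 5,7-dihydroxy-2-(3-hydroxy-4-methoxyphenyl)-8-(4-hydroxybenzyl)-4H-chromen-4-one (achiral) | COc1ccc(-c2cc(=O)c3c(O)cc(O)c(Cc4ccc(O)cc4)c3o2)cc1O | target

Total step count: 3. Longest linear sequence: 3 (1 → 3 → 7 → 8).

Steps most likely to fail

1. Step 2.
- What may go wrong: the aryl transfer may be slower than oligomerisation of the quinone methide through attack of C6 of a second flavone. Loss of the amine may also stay incomplete at the chosen temperature.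
- Fallback: it sets out from 3 and comes back at 7. It replaces the quinone methide by a palladium benzyl complex.
- First, heating 3 in acetic anhydride with potassium acetate, the usual acetolysis of chromone Mannich bases, should give [5,7-diacetoxy-2-(3-acetoxy-4-methoxyphenyl)-4-oxo-4H-chromen-8-yl]methyl acetate F1.
- A Suzuki–Miyaura coupling of this benzylic acetate with 4 follows (Pd(0), 1,5-bis(diphenylphosphino)pentane, K2CO3, tert-amyl alcohol, 80 °C). It should give 8-[4-(benzyloxy)benzyl]diosmetin 5,7,3'-triacetate F2.
- Partial loss of aryl acetates during the coupling is harmless, because methanolysis (cat. K2CO3, MeOH–THF, rt) then removes all of them and delivers 7.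

2. Step 1.
- What may go wrong: site selectivity between C8 and C6 may be imperfect, and ring A may be aminomethylated twice. The polar, zwitterionic products would be hard to separate.
- Check: the C8 assignment should be confirmed by HMBC (CH2 to C7, C8 and C8a) before the key step.
- Fallback: it sets out from 1 and comes back at 3. It installs the C1 unit at the aldehyde level.
- A Duff formylation (hexamethylenetetramine, AcOH, 100 °C, then aq. HCl) should give 5,7-dihydroxy-2-(3-hydroxy-4-methoxyphenyl)-4-oxo-4H-chromene-8-carbaldehyde F3.
- The formyl group deactivates ring A, so substitution stops after one carbon. The neutral regioisomeric aldehydes can be separated by chromatography or crystallisation.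
- Reductive amination of F3 with dimethylamine and NaBH(OAc)3 in THF then gives 3.

3. Step 3.
- What may go wrong: the C2–C3 double bond may be partly saturated, or the hydrogenolysis may stall through low solubility or adsorption of the polyphenol on the catalyst.
- Fallback: it sets out from 7 and comes back at 8, and it is non-reductive.
- Acidolysis of the benzyl ether in trifluoroacetic acid with a large excess of pentamethylbenzene as cation scavenger (rt) cleaves the O–CH2Ph bond by an SN1-type path. The methyl ether and the flavone are left alone, and the scavenger keeps the benzyl cation away from C6.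
- This fallback makes no new compound (F0).

Further compounds
F1 | step 2 | [5,7-diacetoxy-2-(3-acetoxy-4-methoxyphenyl)-4-oxo-4H-chromen-8-yl]methyl acetate | COc1ccc(-c2cc(=O)c3c(OC(C)=O)cc(OC(C)=O)c(COC(C)=O)c3o2)cc1OC(C)=O
F2 | step 2 | 8-[4-(benzyloxy)benzyl]diosmetin 5,7,3'-triacetate | COc1ccc(-c2cc(=O)c3c(OC(C)=O)cc(OC(C)=O)c(Cc4ccc(OCc5ccccc5)cc4)c3o2)cc1OC(C)=O
F3 | step 1 | 5,7-dihydroxy-2-(3-hydroxy-4-methoxyphenyl)-4-oxo-4H-chromene-8-carbaldehyde | COc1ccc(-c2cc(=O)c3c(O)cc(O)c(C=O)c3o2)cc1O
F0 | step 3 | none | none
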